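The furan is not carried through the synthesis; it is created in the fragment union. The bond between furan C2 and the first CH2 of the ten-carbon tether is traced back to the lactone carbonyl of 3,4-dimethyl-5-propylfuran-2(5H)-one, whose ring atoms O1, C2–C5 and both methyl groups come from symmetrical 2,3-dimethylmaleic anhydride. The key step exploits the fact that furan C2 sits between O1 and the fully substituted C3=C4 bond: 10-chlorodecylmagnesium bromide adds 1,2 to that carbonyl, and acid then expels water, so one operation forms the C–C bond and the aromatic tetrasubstituted ring and erases the precursor's only stereocentre. The chloride terminus later becomes a Grignard reagent that an L-serine Weinreb amide acylates.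

Key step: step 3

Remark: ring numbering throughout is O1, C2 (tether), C3 and C4 (methyl), C5 (propyl). Butenolide 5 is used as the racemate because its stereocentre vanishes in step 3. The tetraalkylfurans are handled under argon with light excluded.

Step 1
Reactants: 1 2,3-dimethylmaleic anhydride; 2 n-propylmagnesium chloride
Product: 5 (±)-3,4-dimethyl-5-propylfuran-2(5H)-one, via keto carboxylate 3 (not isolated), via hydroxy carboxylate 4 (not isolated)
Conditions: 2 (1.05 equiv) added to 1, THF, −78 → −20 °C; then MeOH, NaBH4, 0 °C → rt; then 2 M HCl, rt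
Reagents that add atoms: none
Why: Grignard addition to a cyclic anhydride should stop after one addition because the ring opens to the deactivated magnesium keto carboxylate 3, NaBH4 then reduces the ketone 1,2 to 4, and acidification lactonises the (Z)-hydroxy acid, the new C5 stereocentre arising as a racemate that step 3 erases.

Step 2
Reactants: 6 10-chlorodecan-1-ol
Product: 7 1-bromo-10-chlorodecane
Conditions: CBr4, PPh3, CH2Cl2, 0 °C → rt
Reagents that add atoms: carbon tetrabromide, BrC(Br)(Br)Br
Why: Appel reaction, in which the alkoxyphosphonium salt of the primary alcohol is displaced by bromide in an SN2 process while the far less reactive primary chloride is untouched.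

Step 3
Reactants: 7 1-bromo-10-chlorodecane; 5 (±)-3,4-dimethyl-5-propylfuran-2(5H)-one
Product: 10 2-(10-chlorodecyl)-3,4-dimethyl-5-propylfuran, via Grignard reagent 8 (not isolated), via lactolate 9 (not isolated)
Conditions: 7, Mg turnings, THF, 25–35 °C; added to 5 premixed with LaCl3·2LiCl (1.0 equiv), THF, −78 → −30 °C; then 1 M HCl, 0 °C → rt
Reagents that add atoms: none
Why: Magnesium inserts only into the weaker C–Br bond of 7, and the primary Grignard reagent 8, made more oxophilic and less basic by LaCl3·2LiCl, adds 1,2 to the lactone carbonyl C2 of 5 to give lactolate 9, in which the tether CH2 is already bonded to the future furan C2. On acidification 9 ionises to a cyclic oxocarbenium ion and loses the C5 proton next to the propyl group, so that water leaves and the aromatic ring forms. The closest known reaction type is the addition of an organometallic reagent to a 2(5H)-furanone followed by dehydrative aromatisation, the carbon counterpart of the iBu2AlH butenolide-to-furan reduction. No ring is closed, since the five-membered O-heterocycle of 5 is kept and only aromatised. No stereocentre survives, because the lactol carbon is transient and C5 becomes trigonal, which is why racemic 5 suffices. The step needs 1,2- over 1,4-addition (secured by the methyl-blocked, fully substituted C3=C4 bond), one addition instead of two (the Z-alkene holds the alkoxide oxygen on C2, so the lactolate should stay closed at low temperature) and addition over deprotonation at C5 (lanthanum salt and low temperature).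

Step 4
Reactants: 11 N-acetyl-L-serine methyl ester
Product: 12 (S)-2-acetamido-3-hydroxy-N-methoxy-N-methylpropanamide
Conditions: MeNH(OMe)·HCl (2 equiv), iPrMgCl (6 equiv), THF, −20 → 0 °C; then 2 M HCl to pH 6, NaCl, extraction with CHCl3/iPrOH
Reagents that add atoms: N,O-dimethylhydroxylamine hydrochloride, CNOC.Cl
Why: Weinreb amide synthesis by aminolysis of the ester with the chloromagnesium amide of N,O-dimethylhydroxylamine needs no carboxyl activation, so no azlactone can form, and the deprotonated acetamide shields the α-hydrogen, so the L-serine stereocentre should be retained.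

Step 5
Reactants: 10 2-(10-chlorodecyl)-3,4-dimethyl-5-propylfuran; 12 (S)-2-acetamido-3-hydroxy-N-methoxy-N-methylpropanamide
Product: 16 N-[(2S)-13-(3,4-dimethyl-5-propylfuran-2-yl)-1-hydroxy-3-oxotridecan-2-yl]acetamide, via Grignard reagent 13 (not isolated), via magnesium salt 14 (not isolated), via tetrahedral adduct 15 (not isolated)
Conditions: 10, Mg turnings (activated with a little 1,2-dibromoethane), THF, reflux; separately 12 (1.3 equiv), iPrMgCl (2.0 equiv per 12), THF, −20 °C; 13 added to 14, −20 °C → rt; poured into cold 0.5 M HCl, immediate extraction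
Reagents that add atoms: none
Why: Weinreb ketone synthesis, in which sacrificial iPrMgCl removes the OH and NH protons, Grignard reagent 13 adds once to the amide carbonyl, the N-methoxy chelate 15 holds until the cold acidic quench, and the adjacent amidate charge disfavours enolisation, so the (S)-centre taken from L-serine should reach 16 unchanged.

Compound list
1 | 2,3-dimethylmaleic anhydride | CC1=C(C)C(=O)OC1=O | starting material
2 | n-propylmagnesium chloride | CCC[Mg]Cl | starting material
3 | chloromagnesium (Z)-2,3-dimethyl-4-oxohept-2-enoate | CCCC(=O)/C(C)=C(/C)C(=O)O[Mg]Cl | intermediate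
4 | (Z)-4-hydroxy-2,3-dimethylhept-2-enoate, racemic, drawn as the free acid | CCCC(O)/C(C)=C(/C)C(=O)O | intermediate
5 | (±)-3,4-dimethyl-5-propylfuran-2(5H)-one | CCCC1OC(=O)C(C)=C1C | intermediate
6 | 10-chlorodecan-1-ol | OCCCCCCCCCCCl | starting material
7 | 1-bromo-10-chlorodecane | BrCCCCCCCCCCCl | intermediate
8 | 10-chlorodecylmagnesium bromide | ClCCCCCCCCCC[Mg]Br | intermediate
9 | bromomagnesium 2-(10-chlorodecyl)-3,4-dimethyl-5-propyl-2,5-dihydrofuran-2-olate (mixture of diastereomers) | CCCC1OC(CCCCCCCCCCCl)(O[Mg]Br)C(C)=C1C | intermediate
10 | 2-(10-chlorodecyl)-3,4-dimethyl-5-propylfuran | CCCc1oc(CCCCCCCCCCCl)c(C)c1C | intermediate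
11 | N-acetyl-L-serine methyl ester | CC(=O)N[C@@H](CO)C(=O)OC | starting material
12 | (S)-2-acetamido-3-hydroxy-N-methoxy-N-methylpropanamide | CC(=O)N[C@@H](CO)C(=O)N(C)OC | intermediate
13 | 10-(3,4-dimethyl-5-propylfuran-2-yl)decylmagnesium chloride | CCCc1oc(CCCCCCCCCC[Mg]Cl)c(C)c1C | intermediate
14 | N,O-bis(chloromagnesium) salt of 12 | CC(=O)N([Mg]Cl)[C@@H](CO[Mg]Cl)C(=O)N(C)OC | intermediate
15 | chelated tetrahedral adduct of 13 and 14 | CCCc1oc(CCCCCCCCCCC(O[Mg]Cl)(N(C)OC)[C@H](CO[Mg]Cl)N([Mg]Cl)C(C)=O)c(C)c1C | intermediate
16 | N-[(2S)-13-(3,4-dimethyl-5-propylfuran-2-yl)-1-hydroxy-3-oxotridecan-2-yl]acetamide | CCCc1oc(CCCCCCCCCCC(=O)[C@H](CO)NC(C)=O)c(C)c1C | target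

Total step count: 5. Longest linear sequence: 3 steps (1 → 3 → 5, or equally 2 → 3 → 5).

Steps most likely to fail

1. Step 3. Proton transfer from C5–H of the butenolide to the Grignard reagent may outrun carbonyl addition. Opening of the lactolate may also allow a second addition.
 - The fallback sets out from 5 and comes back at 10.
 - Reduction of 5 with iBu2AlH (CH2Cl2, −78 °C) and acidic work-up should give 3,4-dimethyl-2-propylfuran F1 by the same dehydrative aromatisation.
 - n-BuLi/TMEDA (THF, 0 °C) metalates the only free ring position to (3,4-dimethyl-5-propylfuran-2-yl)lithium F2.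
 - Alkylation of F2 with 7 (THF/DMPU, −78 °C → rt) displaces bromide in preference to chloride. It forms the same C2–CH2 bond on the finished ring.

2. Step 5. The doubly deprotonated amide may aggregate or precipitate, so that acyl transfer becomes slow. Long exposure to basic magnesium species may then erode the configuration at the α-carbon or start loss of the β-oxygen.
 - The fallback sets out from 10 and 11 and comes back at 16. It replaces the basic addition by a neutral Fukuyama coupling.
 - Silylation of 11 (TBSCl, imidazole, DMF) gives methyl N-acetyl-O-(tert-butyldimethylsilyl)-L-serinate F3.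
 - Me2AlSEt (from AlMe3 and EtSH, CH2Cl2, 0 °C → rt) converts F3 into S-ethyl (S)-2-acetamido-3-(tert-butyldimethylsilyloxy)propanethioate F4.
 - In parallel, Finkelstein exchange of 10 (NaI, acetone, reflux) gives 2-(10-iododecyl)-3,4-dimethyl-5-propylfuran F5.
 - Zinc insertion (Zn dust, LiCl, THF, 40 °C) converts F5 into 10-(3,4-dimethyl-5-propylfuran-2-yl)decylzinc iodide F6.
 - Coupling of F6 with F4 (PdCl2(PPh3)2, toluene/THF, rt) should give the O-silylated ketone F7.
 - HF·pyridine (THF/pyridine, 0 °C) then releases 16.

3. Step 1. Hydride delivery in the telescoped stage may stall, because the hindered ketone equilibrates with its closed lactolate form, or it may go to the conjugated C=C bond.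
 - The fallback sets out from 3 and comes back at 5.
 - Acidic work-up after the Grignard stage isolates the ring tautomer 5-hydroxy-3,4-dimethyl-5-propylfuran-2(5H)-one F8.
 - Ionic hydrogenation (Et3SiH, CF3CO2H, CH2Cl2, 0 °C → rt) ionises the pseudo-acid hydroxyl group and delivers hydride to C5 of the acyloxocarbenium ion, giving 5.

Further compounds
F1 | step 3 | 3,4-dimethyl-2-propylfuran | CCCc1occ(C)c1C
F2 | step 3 | (3,4-dimethyl-5-propylfuran-2-yl)lithium | CCCc1oc([Li])c(C)c1C
F3 | step 5 | methyl N-acetyl-O-(tert-butyldimethylsilyl)-L-serinate | CC(=O)N[C@@H](CO[Si](C)(C)C(C)(C)C)C(=O)OC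
F4 | step 5 | S-ethyl (S)-2-acetamido-3-(tert-butyldimethylsilyloxy)propanethioate | CCSC(=O)[C@H](CO[Si](C)(C)C(C)(C)C)NC(C)=O
F5 | step 5 | 2-(10-iododecyl)-3,4-dimethyl-5-propylfuran | CCCc1oc(CCCCCCCCCCI)c(C)c1C
F6 | step 5 | 10-(3,4-dimethyl-5-propylfuran-2-yl)decylzinc iodide | CCCc1oc(CCCCCCCCCC[Zn]I)c(C)c1C
F7 | step 5 | N-[(2S)-1-(tert-butyldimethylsilyloxy)-13-(3,4-dimethyl-5-propylfuran-2-yl)-3-oxotridecan-2-yl]acetamide | CCCc1oc(CCCCCCCCCCC(=O)[C@H](CO[Si](C)(C)C(C)(C)C)NC(C)=O)c(C)c1C
F8 | step 1 | 5-hydroxy-3,4-dimethyl-5-propylfuran-2(5H)-one (racemic) | CCCC1(O)OC(=O)C(C)=C1C
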